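**Assumption:** atoms are numbered C1–C16 along the open diterpene chain (C1 = CH2OH carbon, C16 = CH2OAc carbon, C17 = lactone carbonyl on C11). Compounds 13–21 are C11 epimer mixtures, which step 12 makes irrelevant. Imine 5 is taken as a catalogue item (otherwise mix acetaldehyde and tert-butylamine).

## Retrosynthetic overview

1. Target 23 comes from bis-silyl ether 22 by global desilylation.
2. Second ring closure (C11–O6 bond): a new copper-catalysed transannular etherification of the tertiary α-chloro ε-lactone 21 closes the dioxanone and oxepane rings at once and sets C11.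
3. First ring closure (C7–O bond): the C17 acid opens the (6S,7S)-epoxide 20 at C7 with inversion to give the ε-lactone; the epoxide comes from Shi epoxidation of 19.
4. C10–C11 bond: asymmetric Mukaiyama aldol of chloro ketene silyl acetal 14 with aldehyde 7 sets C10.
5. Aldehyde 7 comes from nerol (SeO2, Appel, aza-enolate alkylation). Chloro ester 13 comes from a Z-selective Wittig reaction of 8 with 9.

## Route

Step 1
Reactants: 1 nerol
Product: 2 neryl tert-butyldimethylsilyl ether
Conditions: t-BuMe2SiCl, imidazole, CH2Cl2, 0 °C to rt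
Reagents that add atoms: tert-butyldimethylsilyl chloride, CC(C)(C)[Si](C)(C)Cl
Why: Imidazole-promoted silyl ether formation on the primary allylic alcohol, which leaves the 2Z olefin untouched and creates no stereocentre.

Step 2
Reactants: 2 neryl tert-butyldimethylsilyl ether
Product: 3 (2E,6Z)-8-(tert-butyldimethylsilyloxy)-2,6-dimethylocta-2,6-dien-1-ol
Conditions: SeO2 (0.1 equiv), t-BuOOH (2.5 equiv), salicylic acid (0.1 equiv), CH2Cl2, 0 °C to rt
Reagents that add atoms: tert-butyl hydroperoxide, CC(C)(C)OO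
Why: Catalytic SeO2 allylic oxidation (ene reaction then [2,3]-sigmatropic shift) attacks the more electron-rich distal olefin and oxidises only its E-methyl group, which fixes the 6E geometry.

Step 3
Reactants: 3 (2E,6Z)-8-(tert-butyldimethylsilyloxy)-2,6-dimethylocta-2,6-dien-1-ol
Product: 4 (2Z,6E)-8-bromo-1-(tert-butyldimethylsilyloxy)-3,7-dimethylocta-2,6-diene
Conditions: CBr4, PPh3, CH2Cl2, −20 °C
Reagents that add atoms: carbon tetrabromide, BrC(Br)(Br)Br
Why: The Appel reaction converts the primary allylic alcohol to the bromide by SN2 displacement without allylic transposition or E/Z scrambling.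

Step 4
Reactants: 4 (2Z,6E)-8-bromo-1-(tert-butyldimethylsilyloxy)-3,7-dimethylocta-2,6-diene; 5 N-tert-butylethanimine
Product: 7 (4E,8Z)-10-(tert-butyldimethylsilyloxy)-4,8-dimethyldeca-4,8-dienal, via alkylated imine 6 (not isolated)
Conditions: 5, LiN(iPr)2, THF, 0 °C; 4, −78 to 0 °C; then aq. tartaric acid, pentane, 0 °C
Reagents that add atoms: water, O
Why: Metalloenamine (aza-enolate) alkylation is a clean SN2 reaction at the primary allylic bromide, and mild imine hydrolysis frees the aldehyde (C9–C10) without touching the silyl ether.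

Step 5
Reactants: 8 (4-carboxybutyl)triphenylphosphonium bromide; 9 1-(tert-butyldimethylsilyloxy)propan-2-one
Product: 11 (5Z)-7-hydroxy-6-methylhept-5-enoic acid, via silyl ether acid 10 (not isolated)
Conditions: 8, NaN(SiMe3)2 (2.1 equiv), THF, 0 °C; 9, −78 °C to rt; then 1 M HCl, THF, rt
Reagents that add atoms: none
Why: The Wittig reaction of a non-stabilised ylide with an α-silyloxy ketone is kinetically Z-selective (chain cis to CH2O), which sets the 14Z olefin, and the acidic work-up removes the primary allylic silyl group.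

Step 6
Reactants: 11 (5Z)-7-hydroxy-6-methylhept-5-enoic acid
Product: 12 tert-butyl (5Z)-7-hydroxy-6-methylhept-5-enoate
Conditions: Me2NCH(Ot-Bu)2 (3 equiv), toluene, 80 °C
Reagents that add atoms: N,N-dimethylformamide di-tert-butyl acetal, CN(C)C(OC(C)(C)C)OC(C)(C)C
Why: Esterification by O-alkylation of the carboxylate with the formamide acetal is selective for the acid over the alcohol and needs no strong acid.

Step 7
Reactants: 12 tert-butyl (5Z)-7-hydroxy-6-methylhept-5-enoate
Product: 13 tert-butyl (5Z)-2-chloro-7-hydroxy-6-methylhept-5-enoate (racemic)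
Conditions: LiN(iPr)2 (2.2 equiv), THF, −78 °C; C2Cl6 (1.1 equiv), −78 °C; aq. NH4Cl
Reagents that add atoms: hexachloroethane, ClC(Cl)(Cl)C(Cl)(Cl)Cl
Why: Electrophilic chlorination of the lithium ester enolate (the alkoxide is a spectator) puts the later radical handle on C11, whose configuration does not matter.

Step 8
Reactants: 13 tert-butyl (5Z)-2-chloro-7-hydroxy-6-methylhept-5-enoate; 7 (4E,8Z)-10-(tert-butyldimethylsilyloxy)-4,8-dimethyldeca-4,8-dienal
Product: 15 tert-butyl (5Z)-2-chloro-7-hydroxy-2-[(1S,4E,8Z)-10-(tert-butyldimethylsilyloxy)-1-hydroxy-4,8-dimethyldeca-4,8-dien-1-yl]-6-methylhept-5-enoate, via ketene silyl acetal 14 (not isolated)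
Conditions: 13, LiN(SiMe3)2 (2.1 equiv), Me3SiCl (2.3 equiv), THF, −78 °C, solvent switch; N-tosyl-D-valine (1.1 equiv), BH3·THF (1.0 equiv), CH2Cl2, 0 °C to rt; 7 then crude 14, −78 °C; pH 7 buffer, then citric acid, MeOH
Reagents that add atoms: none
Why: In this oxazaborolidinone-promoted asymmetric Mukaiyama aldol (Kiyooka aldol), the D-valine-derived boron Lewis acid exposes the Re face of the aldehyde, so C10 is formed as S whatever the acetal geometry, and the C10–C11 bond completes the linear C20 chain.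

Step 9
Reactants: 15 aldol diol
Product: 16 tert-butyl (5Z)-7-acetoxy-2-chloro-2-[(1S,4E,8Z)-10-(tert-butyldimethylsilyloxy)-1-hydroxy-4,8-dimethyldeca-4,8-dien-1-yl]-6-methylhept-5-enoate
Conditions: Ac2O (1.1 equiv), pyridine, CH2Cl2, 0 °C
Reagents that add atoms: acetic anhydride, CC(=O)OC(C)=O
Why: Chemoselective acylation takes the unhindered primary allylic hydroxyl, because the C10 hydroxyl sits next to a fully substituted carbon and reacts far more slowly.

Step 10
Reactants: 16 acetate
Product: 19 (5Z)-7-acetoxy-2-chloro-2-[(1S,4E,8Z)-1,10-bis(tert-butyldimethylsilyloxy)-4,8-dimethyldeca-4,8-dien-1-yl]-6-methylhept-5-enoic acid, via silyl ether ester 17 (not isolated), via trimethylsilyl ester 18 (not isolated)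
Conditions: t-BuMe2SiOTf (1.3 equiv), 2,6-lutidine (5 equiv), CH2Cl2, −78 to 0 °C; Me3SiOTf (2 equiv), 0 °C to rt; pH 5 aq. buffer
Reagents that add atoms: tert-butyldimethylsilyl triflate, CC(C)(C)[Si](C)(C)OS(=O)(=O)C(F)(F)F
Why: Silyl triflate silylation blocks O10, which would otherwise attack C7 in a 5-exo mode, and buffered Me3SiOTf then turns the tert-butyl ester into a labile silyl ester (loss of isobutene) that hydrolyses on work-up while the acetate and silyl ethers survive.

Step 11
Reactants: 19 chloro acid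
Product: 21 (4S,7R)-3-[(3Z)-5-acetoxy-4-methylpent-3-en-1-yl]-3-chloro-4-(tert-butyldimethylsilyloxy)-7-[(1S,4Z)-6-(tert-butyldimethylsilyloxy)-1-hydroxy-4-methylhex-4-en-1-yl]-7-methyloxepan-2-one, via epoxy acid 20 (not isolated)
Conditions: 1,2:4,5-di-O-isopropylidene-β-L-erythro-2,3-hexodiulo-2,6-pyranose (0.3 equiv), KHSO5 (1.3 equiv, as 2KHSO5·KHSO4·K2SO4), K2CO3, Bu4NHSO4, Na2B4O7 buffer, MeCN/CH2(OMe)2/H2O, 0 °C; acidify to pH 4, extract; then (CF3)2CHOH/CH2Cl2 1:4, 5 mM, rt
Reagents that add atoms: potassium peroxymonosulfate, [K+].OOS(=O)(=O)[O-]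
Why: Shi epoxidation with the L-fructose-derived ketone picks the only olefin without an allylic C–O bond and gives the (6S,7S)-epoxide, after which the acidic α-chloro acid opens it at tertiary C7 in a 7-exo-tet, SN2-like lactonisation with inversion (hydrogen-bond activation, fully substituted C7 and C11 aid closure), which sets 7R and frees the 6S carbinol.

Step 12
Reactants: 21 hydroxy chloro ε-lactone
Product: 22 O1,O10-bis(tert-butyldimethylsilyl) ether of the target (dioxabicyclo[3.2.2]nonanone core)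
Conditions: [Cu(MeCN)4]PF6 (10 mol%), tris(2-pyridylmethyl)amine (11 mol%), Cs2CO3 (1.5 equiv), MeCN/toluene 1:1, 5 mM, degassed, 45 °C
Reagents that add atoms: none
Why: Proposed new method: monovalent copper abstracts chlorine from the tertiary α-chloro lactone (atom-transfer activation) to give a planar α-acyl radical at C11 while the C6 alkoxide binds the divalent copper formed, and radical capture followed by C–O reductive elimination from trivalent copper closes the six-membered dioxanone ring; because the C6–O arm hangs from C7 on one face of the lactone only, both C11 epimers converge on 11R, and the trans, silylated O10 cannot compete; the closest known reaction types are the intermolecular copper-catalysed etherification of tertiary α-bromo carbonyl compounds with alcohols and atom-transfer radical cyclisation.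

Step 13
Reactants: 22 bis-silyl ether
Product: 23 target CNP0174851.1
Conditions: HF·pyridine, pyridine, THF, 0 °C to rt
Reagents that add atoms: none
Why: Fluoride-mediated desilylation removes both silyl ethers under buffered conditions that leave the acetate, the lactone, the Z olefins and all four stereocentres unchanged.

## Compound list

1 | nerol, (2Z)-3,7-dimethylocta-2,6-dien-1-ol | CC(C)=CCC/C(C)=C\CO | starting material
2 | neryl tert-butyldimethylsilyl ether | CC(C)=CCC/C(C)=C\CO[Si](C)(C)C(C)(C)C | intermediate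
3 | (2E,6Z)-8-(tert-butyldimethylsilyloxy)-2,6-dimethylocta-2,6-dien-1-ol | OC/C(C)=C/CC/C(C)=C\CO[Si](C)(C)C(C)(C)C | intermediate
4 | (2Z,6E)-8-bromo-1-(tert-butyldimethylsilyloxy)-3,7-dimethylocta-2,6-diene | BrC/C(C)=C/CC/C(C)=C\CO[Si](C)(C)C(C)(C)C | intermediate
5 | N-tert-butylethanimine | CC=NC(C)(C)C | starting material
6 | N-tert-butyl imine of aldehyde 7 | CC(C)(C)N=CCC/C(C)=C/CC/C(C)=C\CO[Si](C)(C)C(C)(C)C | intermediate
7 | (4E,8Z)-10-(tert-butyldimethylsilyloxy)-4,8-dimethyldeca-4,8-dienal | O=CCC/C(C)=C/CC/C(C)=C\CO[Si](C)(C)C(C)(C)C | intermediate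
8 | (4-carboxybutyl)triphenylphosphonium bromide | [Br-].OC(=O)CCCC[P+](c1ccccc1)(c1ccccc1)c1ccccc1 | starting material
9 | 1-(tert-butyldimethylsilyloxy)propan-2-one | CC(=O)CO[Si](C)(C)C(C)(C)C | starting material
10 | (5Z)-7-(tert-butyldimethylsilyloxy)-6-methylhept-5-enoic acid | CC(C)(C)[Si](C)(C)OC/C(C)=C\CCCC(O)=O | intermediate
11 | (5Z)-7-hydroxy-6-methylhept-5-enoic acid | OC/C(C)=C\CCCC(O)=O | intermediate
12 | tert-butyl (5Z)-7-hydroxy-6-methylhept-5-enoate | OC/C(C)=C\CCCC(=O)OC(C)(C)C | intermediate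
13 | tert-butyl (5Z)-2-chloro-7-hydroxy-6-methylhept-5-enoate (racemic) | OC/C(C)=C\CCC(Cl)C(=O)OC(C)(C)C | intermediate
14 | chloro ketene tert-butyl trimethylsilyl acetal of 13, O7-trimethylsilyl ether | C[Si](C)(C)OC/C(C)=C\CCC(Cl)=C(OC(C)(C)C)O[Si](C)(C)C | intermediate
15 | aldol diol, 10S, C11 epimers | OC/C(C)=C\CCC(Cl)(C(=O)OC(C)(C)C)[C@@H](O)CC/C(C)=C/CC/C(C)=C\CO[Si](C)(C)C(C)(C)C | intermediate
16 | C16 acetate of 15 | CC(=O)OC/C(C)=C\CCC(Cl)(C(=O)OC(C)(C)C)[C@@H](O)CC/C(C)=C/CC/C(C)=C\CO[Si](C)(C)C(C)(C)C | intermediate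
17 | O10-tert-butyldimethylsilyl ether of 16 | CC(=O)OC/C(C)=C\CCC(Cl)(C(=O)OC(C)(C)C)[C@@H](O[Si](C)(C)C(C)(C)C)CC/C(C)=C/CC/C(C)=C\CO[Si](C)(C)C(C)(C)C | intermediate
18 | trimethylsilyl ester of acid 19 | CC(=O)OC/C(C)=C\CCC(Cl)(C(=O)O[Si](C)(C)C)[C@@H](O[Si](C)(C)C(C)(C)C)CC/C(C)=C/CC/C(C)=C\CO[Si](C)(C)C(C)(C)C | intermediate
19 | α-chloro-β-silyloxy acid, 10S | CC(=O)OC/C(C)=C\CCC(Cl)(C(O)=O)[C@@H](O[Si](C)(C)C(C)(C)C)CC/C(C)=C/CC/C(C)=C\CO[Si](C)(C)C(C)(C)C | intermediate
20 | (6S,7S)-epoxy acid, 10S | CC(=O)OC/C(C)=C\CCC(Cl)(C(O)=O)[C@@H](O[Si](C)(C)C(C)(C)C)CC[C@]1(C)O[C@H]1CC/C(C)=C\CO[Si](C)(C)C(C)(C)C | intermediate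
21 | hydroxy chloro ε-lactone, 6S,7R,10S, C11 epimers | CC(=O)OC/C(C)=C\CCC1(Cl)[C@@H](O[Si](C)(C)C(C)(C)C)CC[C@](C)([C@@H](O)CC/C(C)=C\CO[Si](C)(C)C(C)(C)C)OC1=O | intermediate
22 | O1,O10-bis(tert-butyldimethylsilyl) ether of the target, 6S,7R,10S,11R | CC(=O)OC/C(C)=C\CC[C@@]12O[C@@H](CC/C(C)=C\CO[Si](C)(C)C(C)(C)C)[C@@](C)(CC[C@@H]1O[Si](C)(C)C(C)(C)C)OC2=O | intermediate
23 | CNP0174851.1 | CC(=O)OC/C(C)=C\CC[C@@]12O[C@@H](CC/C(C)=C\CO)[C@@](C)(CC[C@@H]1O)OC2=O | target

## Step count and risks

Total step count: 13. Longest linear sequence: 10 steps (1 → 2 → 3 → 4 → 7 → 15 → 16 → 19 → 21 → 22 → 23).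

**Step 12 (the new step).** The α-acyl radical may be reduced or lose HCl instead of forming the C–O bond. The fallback sets out from 21 and comes back at 22, and it moves the ether-forming event from C11 to C6 using known chemistry only. The same radical is trapped by TEMPO (Cu powder, [Cu(MeCN)4]PF6, tris(2-pyridylmethyl)amine) to give the alkoxyamine F1. Zn/AcOH cleaves the N–O bond to give the tertiary α-hydroxy lactone F2. Dess–Martin periodinane oxidises only the secondary C6 carbinol to give the keto lactone F3, which sits in equilibrium with its bridged hemiketal. Reductive etherification with Et3SiH/Me3SiOTf at −78 °C should deliver hydride to the oxocarbenium ion from the side of the flat lactone bridge, which would give 6S and hence 22. Only the F2 epimer with the C11 hydroxyl on the C6 face can bridge, so material may be lost here.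

**Step 11.** Over-epoxidation of the allylic ether or acetate olefins is possible, and the seven-membered closure may be slow. The fallback sets out from 20 and comes back at 21, closing the lactone at the acyl–oxygen bond instead. Dilute aqueous HClO4 in THF at 0 °C hydrolyses the epoxide with inversion at C7 to give the dihydroxy acid F4. Et3SiCl/imidazole caps the secondary C6 hydroxyl (the silyl ester is lost on work-up) to give the triethylsilyl ether acid F5. Shiina lactonisation (2-methyl-6-nitrobenzoic anhydride, 4-(dimethylamino)pyridine, slow addition, toluene) closes the ring on the tertiary hydroxyl to give the protected lactone F6, although acylating a tertiary alcohol this way is itself demanding. Pyridinium p-toluenesulfonate in EtOH at 0 °C removes the triethylsilyl group to give 21.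

**Step 8.** The enantioselectivity with a tetrasubstituted chloro ketene acetal is uncertain. The fallback sets out from 13 and 7 and comes back at 16, replacing the reagent-controlled aldol by oxidation and catalyst-controlled reduction. The lithium enolate of 13 (LiN(SiMe3)2, 2.1 equiv, −78 °C) adds to 7 and is quenched cold with AcOH (interrupted Darzens reaction) to give the chlorohydrin diol F7 as a C10 mixture. Ac2O/pyridine gives the primary acetate F8. Dess–Martin periodinane gives the α-chloro-β-keto ester F9. Corey–Bakshi–Shibata reduction with the (R)-B-methyl oxazaborolidine and catecholborane at −78 °C differentiates the fully substituted C11 from the C9 methylene and should give the 10S alcohol 16.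

## Further compounds

F1 | step 12 | C11 2,2,6,6-tetramethylpiperidin-1-yloxy lactone | CC(=O)OC/C(C)=C\CCC1(ON2C(C)(C)CCCC2(C)C)[C@@H](O[Si](C)(C)C(C)(C)C)CC[C@](C)([C@@H](O)CC/C(C)=C\CO[Si](C)(C)C(C)(C)C)OC1=O
F2 | step 12 | C11 tertiary α-hydroxy lactone | CC(=O)OC/C(C)=C\CCC1(O)[C@@H](O[Si](C)(C)C(C)(C)C)CC[C@](C)([C@@H](O)CC/C(C)=C\CO[Si](C)(C)C(C)(C)C)OC1=O
F3 | step 12 | C6 keto C11 hydroxy lactone | CC(=O)OC/C(C)=C\CCC1(O)[C@@H](O[Si](C)(C)C(C)(C)C)CC[C@](C)(C(=O)CC/C(C)=C\CO[Si](C)(C)C(C)(C)C)OC1=O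
F4 | step 11 | (6S,7R)-dihydroxy acid | CC(=O)OC/C(C)=C\CCC(Cl)(C(O)=O)[C@@H](O[Si](C)(C)C(C)(C)C)CC[C@@](C)(O)[C@@H](O)CC/C(C)=C\CO[Si](C)(C)C(C)(C)C
F5 | step 11 | O6-triethylsilyl ether of F4 | CC(=O)OC/C(C)=C\CCC(Cl)(C(O)=O)[C@@H](O[Si](C)(C)C(C)(C)C)CC[C@@](C)(O)[C@@H](O[Si](CC)(CC)CC)CC/C(C)=C\CO[Si](C)(C)C(C)(C)C
F6 | step 11 | O6-triethylsilyl ether of lactone 21 | CC(=O)OC/C(C)=C\CCC1(Cl)[C@@H](O[Si](C)(C)C(C)(C)C)CC[C@](C)([C@@H](O[Si](CC)(CC)CC)CC/C(C)=C\CO[Si](C)(C)C(C)(C)C)OC1=O
F7 | step 8 | chlorohydrin diol, C10 and C11 mixture | OC/C(C)=C\CCC(Cl)(C(=O)OC(C)(C)C)C(O)CC/C(C)=C/CC/C(C)=C\CO[Si](C)(C)C(C)(C)C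
F8 | step 8 | C16 acetate of F7 | CC(=O)OC/C(C)=C\CCC(Cl)(C(=O)OC(C)(C)C)C(O)CC/C(C)=C/CC/C(C)=C\CO[Si](C)(C)C(C)(C)C
F9 | step 8 | α-chloro-β-keto ester | CC(=O)OC/C(C)=C\CCC(Cl)(C(=O)OC(C)(C)C)C(=O)CC/C(C)=C/CC/C(C)=C\CO[Si](C)(C)C(C)(C)C
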